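Ring B (C5–C10 in labdane numbering; ring A is C1–C5 plus C10, the side chain C11–C16, the aldehyde carbon C17) is cut across C5–C10 and C7–C8, a formal (3+3) disconnection. C10 and C8 both flank C9, so if C11–C12 form an enal on C9, C10 and C8 are its two γ-carbons; C5 and C7 are the β- and carbonyl carbons of a second enal, tethered through ring A. One amine-catalysed cascade on this acyclic bis-enal, vinylogous Michael addition (C10 to C5, closing ring A, setting C5 and C10) then vinylogous aldol condensation (C8 to C7, closing ring B), gives the trans-decalin; the activating C12 aldehyde later carries the butenolide.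

Key step: step 9

Remark: C18 and C19 are the two CH2OH carbons on C4 and C20 is the C10 methyl; compounds 3 to 13 are racemic at the future C10, which becomes planar in step 9.

Step 1
Reactants: 1 methyl 3-oxopentanoate; 2 1-bromo-3-chloropropane
Product: 3 methyl 7-chloro-4-methyl-3-oxoheptanoate (racemic)
Conditions: NaH, THF, 0 °C; n-BuLi, 0 °C; then 2, 0 °C to rt; aq. HCl
Reagents that add atoms: none
Why: The β-keto ester dianion should react at its more nucleophilic terminal (γ) carbon and displace bromide in preference to chloride (γ-alkylation of a β-keto ester dianion, SN2), forming the future C10 as a racemate that is planarised later.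

Step 2
Reactants: 3 methyl 7-chloro-4-methyl-3-oxoheptanoate
Product: 4 methyl (2Z)-7-chloro-4-methyl-3-[(trifluoromethylsulfonyl)oxy]hept-2-enoate
Conditions: NaH, Et2O, 0 °C; Tf2O, −20 to 0 °C
Reagents that add atoms: trifluoromethanesulfonic anhydride, O=S(=O)(OS(=O)(=O)C(F)(F)F)C(F)(F)F
Why: O-Sulfonylation of the chelated sodium enolate should give the (Z)-enol triflate (enol triflate formation), a vinyl electrophile for cross-coupling.

Step 3
Reactants: 4 methyl (2Z)-7-chloro-4-methyl-3-[(trifluoromethylsulfonyl)oxy]hept-2-enoate; 5 (1,3-dioxolan-2-ylmethyl)zinc bromide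
Product: 6 methyl (2E)-7-chloro-3-(1,3-dioxolan-2-ylmethyl)-4-methylhept-2-enoate
Conditions: Pd(PPh3)4 (5 mol %), THF, 50 °C
Reagents that add atoms: none
Why: Negishi coupling under zerovalent palladium catalysis should replace the triflate with retention of alkene geometry; the alkyl chloride is inert and the cyclic acetal keeps the β-alkoxy organozinc from eliminating.

Step 4
Reactants: 6 methyl (2E)-7-chloro-3-(1,3-dioxolan-2-ylmethyl)-4-methylhept-2-enoate; 7 diethyl malonate
Product: 8 diethyl 2-[(5E)-5-(1,3-dioxolan-2-ylmethyl)-7-methoxy-4-methyl-7-oxohept-5-en-1-yl]propanedioate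
Conditions: NaH, 7 (1.5 equiv), NaI (10 mol %), DMF, 80 °C
Reagents that add atoms: none
Why: Sodiomalonate should displace the primary chloride with iodide catalysis (malonic ester alkylation, SN2), while the hindered β,β-disubstituted enoate resists conjugate addition.

Step 5
Reactants: 8 diethyl 2-[(5E)-5-(1,3-dioxolan-2-ylmethyl)-7-methoxy-4-methyl-7-oxohept-5-en-1-yl]propanedioate; 9 ethyl propiolate
Product: 10 diethyl 2-[(5E)-5-(1,3-dioxolan-2-ylmethyl)-7-methoxy-4-methyl-7-oxohept-5-en-1-yl]-2-[(1E)-3-ethoxy-3-oxoprop-1-en-1-yl]propanedioate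
Conditions: NaH (10 mol %), THF, 0 °C to rt
Reagents that add atoms: none
Why: Base-catalysed Michael addition of the tertiary malonate carbanion to the ynoate should create the quaternary C4 and the acrylate arm, mainly as the (E)-isomer, and any (Z)-isomer converges under the iminium catalysis of step 9.

Step 6
Reactants: 10 diethyl 2-[(5E)-5-(1,3-dioxolan-2-ylmethyl)-7-methoxy-4-methyl-7-oxohept-5-en-1-yl]-2-[(1E)-3-ethoxy-3-oxoprop-1-en-1-yl]propanedioate
Product: 11 2-[(5E)-5-(1,3-dioxolan-2-ylmethyl)-7-hydroxy-4-methylhept-5-en-1-yl]-2-[(1E)-3-hydroxyprop-1-en-1-yl]propane-1,3-diol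
Conditions: i-Bu2AlH (10 equiv), CH2Cl2, −78 to 0 °C; aq. sodium potassium tartrate
Reagents that add atoms: none
Why: i-Bu2AlH should reduce all four esters by 1,2-hydride delivery (ester reduction) and leave the two alkenes and the dioxolane untouched.

Step 7
Reactants: 11 2-[(5E)-5-(1,3-dioxolan-2-ylmethyl)-7-hydroxy-4-methylhept-5-en-1-yl]-2-[(1E)-3-hydroxyprop-1-en-1-yl]propane-1,3-diol
Product: 12 (2E)-3-(1,3-dioxolan-2-ylmethyl)-7-{5-[(1E)-3-hydroxyprop-1-en-1-yl]-2,2-dimethyl-1,3-dioxan-5-yl}-4-methylhept-2-en-1-ol
Conditions: Me2C(OMe)2, PPTS (5 mol %), acetone, rt; aq. NaHCO3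
Reagents that add atoms: 2,2-dimethoxypropane, COC(C)(C)OC
Why: Acid-catalysed transacetalisation should close the six-membered isopropylidene acetal on the 1,3-diol (acetonide protection), and mixed ketals on the allylic alcohols are lost on aqueous work-up.

Step 8
Reactants: 12 (2E)-3-(1,3-dioxolan-2-ylmethyl)-7-{5-[(1E)-3-hydroxyprop-1-en-1-yl]-2,2-dimethyl-1,3-dioxan-5-yl}-4-methylhept-2-en-1-ol
Product: 13 (2E)-3-(1,3-dioxolan-2-ylmethyl)-7-{2,2-dimethyl-5-[(1E)-3-oxoprop-1-en-1-yl]-1,3-dioxan-5-yl}-4-methylhept-2-enal
Conditions: MnO2 (20 equiv), CH2Cl2, rt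
Reagents that add atoms: none
Why: MnO2 should oxidise both allylic alcohols to the enals under neutral conditions (allylic oxidation).

Step 9
Reactants: 13 (2E)-3-(1,3-dioxolan-2-ylmethyl)-7-{2,2-dimethyl-5-[(1E)-3-oxoprop-1-en-1-yl]-1,3-dioxan-5-yl}-4-methylhept-2-enal
Product: 15 bicyclic dienal with rings A and B closed (C7=C8 and exocyclic C9=C11–C12HO), via ring-A Michael adduct 14 (not isolated)
Conditions: (R)-2-[diphenyl(trimethylsilyloxy)methyl]pyrrolidine (20 mol %), PhCO2H (20 mol %), PhMe (0.02 M), rt to 40 °C
Reagents that add atoms: none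
Why: Proposed new method: the chiral secondary amine should turn the C5=C6–C7 enal into its iminium ion and the C12 enal into the C9=C10 dienamine, whose γ-carbon C10 adds to C5 (vinylogous Michael addition, 6-exo-trig, ring A) to give 14; proton transfer then forms the dienamine through C8, which attacks the freed C7 aldehyde (vinylogous aldol addition, 6-exo-trig at the carbonyl, ring B) and loses water to the linearly conjugated dienal 15. The closest known reactions are the amine-catalysed vinylogous Michael addition of dienamines to iminium ions, the formal (3+3) condensations of two enals and the vinylogous aldol condensation of β-alkyl enals, here run intramolecularly with formation of a quaternary carbon. C5 is set by the catalyst, whose diphenyl(silyloxy)methyl group shields the Si face of the (E)-iminium ion so that C10 adds to the Re face, and C10 follows from a chair-like transition state with the methyl group axial and the C9 unit equatorial, which places the two arms trans as the trans ring fusion requires. The step needs C10 to be the first nucleophile and C8 the second: attack on C5 through C11 or C8 would give eight-membered rings, the acceptor enal has no γ-hydrogen because C4 is quaternary and cannot act as donor, and closure of the aldehyde enamine carbon C6 on C12 (the amino-Diels–Alder mode) has to build a bond at a carbon flanked by C5 and its two quaternary neighbours, whereas C8 meets the unhindered C7 aldehyde and its closure is made irreversible by dehydration.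

Step 10
Reactants: 15 bicyclic dienal
Product: 16 saturated aldehyde (C9–CH2CHO, C8 dioxolanyl axial)
Conditions: H2 (1 atm), Pd/C (10 wt %), EtOAc, rt
Reagents that add atoms: none
Why: Heterogeneous hydrogenation should saturate both C=C bonds from the face opposite the axial C10 methyl group, which sets C9 with the side chain equatorial (substrate control) and places the C8 acetal axial; either C8 epimer is corrected in step 13.

Step 11
Reactants: 16 saturated aldehyde; 17 3-(triphenylphosphoranylidene)dihydrofuran-2(3H)-one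
Product: 18 (E)-α-alkylidene lactone
Conditions: PhMe, 80 °C
Reagents that add atoms: none
Why: Wittig reaction of the stabilised lactone ylide with the unhindered aldehyde should give the (E)-α-alkylidene lactone.

Step 12
Reactants: 18 (E)-α-alkylidene lactone
Product: 19 acetal-protected butenolide
Conditions: RuHCl(CO)(PPh3)3 (5 mol %), PhMe, 100 °C
Reagents that add atoms: none
Why: Reversible Ru–H addition to the exocyclic enoate double bond and β-hydride elimination toward C14 should move the alkene into the ring to give the more stable butenolide (metal hydride catalysed alkene isomerisation).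

Step 13
Reactants: 19 acetal-protected butenolide
Product: 20 target CNP0332660.1
Conditions: 1 M aq. HCl, THF, 45 °C
Reagents that add atoms: water, O
Why: Aqueous acid should hydrolyse both acetals, and the liberated axial C8 aldehyde should epimerise through its enol to the equatorial isomer, which removes the 1,3-diaxial contact with the C10 methyl group (acetal hydrolysis with thermodynamic epimerisation).

Compound list

1 | methyl 3-oxopentanoate | CCC(=O)CC(=O)OC | starting material
2 | 1-bromo-3-chloropropane | ClCCCBr | starting material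
3 | methyl 7-chloro-4-methyl-3-oxoheptanoate (racemic) | COC(=O)CC(=O)C(C)CCCCl | intermediate
4 | methyl (2Z)-7-chloro-4-methyl-3-[(trifluoromethylsulfonyl)oxy]hept-2-enoate (racemic) | COC(=O)/C=C(\OS(=O)(=O)C(F)(F)F)C(C)CCCCl | intermediate
5 | (1,3-dioxolan-2-ylmethyl)zinc bromide | Br[Zn]CC1OCCO1 | starting material
6 | methyl (2E)-7-chloro-3-(1,3-dioxolan-2-ylmethyl)-4-methylhept-2-enoate (racemic) | COC(=O)/C=C(\CC1OCCO1)C(C)CCCCl | intermediate
7 | diethyl malonate | CCOC(=O)CC(=O)OCC | starting material
8 | diethyl 2-[(5E)-5-(1,3-dioxolan-2-ylmethyl)-7-methoxy-4-methyl-7-oxohept-5-en-1-yl]propanedioate (racemic) | COC(=O)/C=C(\CC1OCCO1)C(C)CCCC(C(=O)OCC)C(=O)OCC | intermediate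
9 | ethyl propiolate | C#CC(=O)OCC | starting material
10 | diethyl 2-[(5E)-5-(1,3-dioxolan-2-ylmethyl)-7-methoxy-4-methyl-7-oxohept-5-en-1-yl]-2-[(1E)-3-ethoxy-3-oxoprop-1-en-1-yl]propanedioate (racemic) | COC(=O)/C=C(\CC1OCCO1)C(C)CCCC(/C=C/C(=O)OCC)(C(=O)OCC)C(=O)OCC | intermediate
11 | 2-[(5E)-5-(1,3-dioxolan-2-ylmethyl)-7-hydroxy-4-methylhept-5-en-1-yl]-2-[(1E)-3-hydroxyprop-1-en-1-yl]propane-1,3-diol (racemic) | OC/C=C(\CC1OCCO1)C(C)CCCC(CO)(CO)/C=C/CO | intermediate
12 | (2E)-3-(1,3-dioxolan-2-ylmethyl)-7-{5-[(1E)-3-hydroxyprop-1-en-1-yl]-2,2-dimethyl-1,3-dioxan-5-yl}-4-methylhept-2-en-1-ol (racemic) | OC/C=C(\CC1OCCO1)C(C)CCCC2(/C=C/CO)COC(C)(C)OC2 | intermediate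
13 | (2E)-3-(1,3-dioxolan-2-ylmethyl)-7-{2,2-dimethyl-5-[(1E)-3-oxoprop-1-en-1-yl]-1,3-dioxan-5-yl}-4-methylhept-2-enal (racemic) | O=C/C=C(\CC1OCCO1)C(C)CCCC2(/C=C/C=O)COC(C)(C)OC2 | intermediate
14 | ring-A Michael adduct: (2E)-3-(1,3-dioxolan-2-ylmethyl)-3-[3,3,8-trimethyl-7-(2-oxoethyl)-2,4-dioxaspiro[5.5]undecan-8-yl]prop-2-enal, the two side chains trans on the cyclohexane, C5 and C10 configured as in the target | C[C@@]1(/C(CC2OCCO2)=C/C=O)CCCC3(COC(C)(C)OC3)[C@H]1CC=O | intermediate
15 | bicyclic dienal: trans-fused decalin (C5 and C10 as in the target) with the 18,19-diol as acetonide, a C7=C8 double bond, 1,3-dioxolan-2-yl on C8 and an exocyclic C9=C11H–C12HO unit with CHO cis to C8 | C[C@@]12CCCC3(COC(C)(C)OC3)[C@H]1CC=C(C4OCCO4)/C2=C\C=O | intermediate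
16 | saturated aldehyde: trans-decalin with the 18,19-acetonide; C9 carries CH2CHO with C9–H trans to the C10 methyl group (as in the target); C8 carries 1,3-dioxolan-2-yl cis to the C10 methyl group (axial, 8-epi) | C[C@@]12CCCC3(COC(C)(C)OC3)[C@H]1CC[C@@H](C4OCCO4)[C@H]2CC=O | intermediate
17 | 3-(triphenylphosphoranylidene)dihydrofuran-2(3H)-one | O=C1OCCC1=P(c2ccccc2)(c3ccccc3)c4ccccc4 | starting material
18 | (E)-α-alkylidene lactone: 16 with the CHO converted into CH=C3 of dihydrofuran-2(3H)-one, the C11 chain trans to the lactone carbonyl | C[C@@]12CCCC3(COC(C)(C)OC3)[C@H]1CC[C@@H](C4OCCO4)[C@H]2C/C=C5\CCOC5=O | intermediate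
19 | acetal-protected butenolide: as 16 but with C9 carrying 2-(2-oxo-2,5-dihydrofuran-3-yl)ethyl | C[C@@]12CCCC3(COC(C)(C)OC3)[C@H]1CC[C@@H](C4OCCO4)[C@H]2CCC5=CCOC5=O | intermediate
20 | target CNP0332660.1, (5S,8S,9R,10S) in labdane numbering: 18,19-diol, C8 equatorial CHO, C9 2-(2-oxo-2,5-dihydrofuran-3-yl)ethyl | C[C@@]12CCCC(CO)(CO)[C@H]1CC[C@H](C=O)[C@H]2CCC1=CCOC1=O | target

Total step count: 13. Longest linear sequence: 13 steps.

Steps most likely to fail

Step 9 (Proposed new method). The hindered dienamine may fail to add to the iminium ion, or the Michael adduct may close between C6 and C12 (amino-Diels–Alder mode) or through C11 instead of C8. The fallback uses known chemistry, sets out from 8 and returns at 15. Ozonolysis of 8 (O3, CH2Cl2–MeOH, −78 °C; Me2S) cleaves the enoate and should give diethyl 2-[6-(1,3-dioxolan-2-yl)-4-methyl-5-oxohexyl]propanedioate F1. Base-catalysed Michael addition to ethyl propiolate 9 gives the keto triester F2, i-Bu2AlH reduces the three esters and the ketone to the tetraol F3, and 2,2-dimethoxypropane with PPTS gives the acetonide diol F4. DMP (1,1,1-triacetoxy-1,1-dihydro-1,2-benziodoxol-3(1H)-one) oxidises the allylic and the secondary alcohol to the keto enal F5. A Robinson-type annulation of F5 with a chiral primary amine salt (9-amino-9-deoxy-epi-cinchona type, the pseudo-enantiomer that sends C10 to the Re face of C5) then forms the same two bonds: Michael addition of the ketone α-carbon C10 to C5, then aldol condensation of C8 on C7. It should give the bicyclic enone F6; because C9 is a carbonyl carbon here, neither the Diels–Alder-type closure nor a closure through C11 exists. Addition of HC≡CMgBr with CeCl3 (THF, −78 °C) to the C9 ketone gives the propargylic alcohol F7, and Meyer–Schuster rearrangement (Ph3PAuNTf2, 2 mol %, wet MeOH, rt) gives 15.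

Step 10. Hydrogen may be delivered to both faces of C9, a centre that cannot be corrected later, and the allylic acetal or the aldehyde may be reduced. The fallback sets out from 15 and returns at 16. Iminium-catalysed transfer hydrogenation with diethyl 2,6-dimethyl-1,4-dihydropyridine-3,5-dicarboxylate and a chiral imidazolidinone salt should reduce only the C9=C11 bond, with catalyst-controlled hydride delivery to C9, and give the unsaturated aldehyde F8. H2 over Pd/C then saturates the remaining C7=C8 bond, whose C8 configuration is not critical, to give 16.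

Step 12. The exocyclic double bond may migrate incompletely, or toward C11 (deconjugation) instead of into the lactone ring. The fallback sets out from 16 and returns at 19, bypassing 18. NaBH4 (MeOH, 0 °C) reduces 16 to the primary alcohol F9, and I2, PPh3 and imidazole give the primary iodide F10. Nickel-catalysed reductive cross-electrophile coupling of F10 with 3-bromofuran-2(5H)-one (NiBr2(dme), 4,4′-di-tert-butyl-2,2′-bipyridine, Zn, DMA, rt) should install the butenolide directly and give 19.

Further compounds

F1 | step 9 | diethyl 2-[6-(1,3-dioxolan-2-yl)-4-methyl-5-oxohexyl]propanedioate (racemic) | CCOC(=O)C(CCCC(C)C(=O)CC1OCCO1)C(=O)OCC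
F2 | step 9 | diethyl 2-[6-(1,3-dioxolan-2-yl)-4-methyl-5-oxohexyl]-2-[(1E)-3-ethoxy-3-oxoprop-1-en-1-yl]propanedioate (racemic) | CCOC(=O)/C=C/C(CCCC(C)C(=O)CC1OCCO1)(C(=O)OCC)C(=O)OCC
F3 | step 9 | 2-[6-(1,3-dioxolan-2-yl)-5-hydroxy-4-methylhexyl]-2-[(1E)-3-hydroxyprop-1-en-1-yl]propane-1,3-diol (diastereomer mixture) | OC/C=C/C(CO)(CO)CCCC(C)C(O)CC1OCCO1
F4 | step 9 | 1-(1,3-dioxolan-2-yl)-6-{5-[(1E)-3-hydroxyprop-1-en-1-yl]-2,2-dimethyl-1,3-dioxan-5-yl}-3-methylhexan-2-ol (diastereomer mixture) | OC/C=C/C1(CCCC(C)C(O)CC2OCCO2)COC(C)(C)OC1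
F5 | step 9 | (2E)-3-{5-[6-(1,3-dioxolan-2-yl)-4-methyl-5-oxohexyl]-2,2-dimethyl-1,3-dioxan-5-yl}prop-2-enal (racemic) | O=C/C=C/C1(CCCC(C)C(=O)CC2OCCO2)COC(C)(C)OC1
F6 | step 9 | bicyclic enone: trans-fused decalin (C5 and C10 as in the target) with the 18,19-acetonide, C9 ketone, C7=C8 double bond and 1,3-dioxolan-2-yl on C8 | C[C@@]12CCCC3(COC(C)(C)OC3)[C@H]1CC=C(C4OCCO4)C2=O
F7 | step 9 | propargylic alcohol: F6 with C9 carrying OH and ethynyl (either C9 epimer) | C[C@@]12CCCC3(COC(C)(C)OC3)[C@H]1CC=C(C4OCCO4)C2(O)C#C
F8 | step 10 | unsaturated aldehyde: 15 with the C9=C11 bond reduced (C9–H trans to the C10 methyl group) and C7=C8 retained | C[C@@]12CCCC3(COC(C)(C)OC3)[C@H]1CC=C(C4OCCO4)[C@H]2CC=O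
F9 | step 12 | primary alcohol: 16 with CH2CHO reduced to CH2CH2OH | C[C@@]12CCCC3(COC(C)(C)OC3)[C@H]1CC[C@@H](C4OCCO4)[C@H]2CCO
F10 | step 12 | primary iodide: 16 with CH2CHO converted into CH2CH2I | C[C@@]12CCCC3(COC(C)(C)OC3)[C@H]1CC[C@@H](C4OCCO4)[C@H]2CCI
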